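The cyclohexenone (ring numbering: C1 carbonyl, C2=C3, C4 methoxy, C5 methylene, C6 quaternary) is cut at the enone C2=C3 bond and at C5–C6. One Robinson-type operation, Michael addition then aldol condensation of a β-keto lactone with 2-methoxyacrolein, makes both; it exploits the 1,5-relationship of the C1 ketone and C3 through C6–C5–C4. In the precursor C6 is the α-carbon of a γ-lactone closed onto the side-chain carbinol oxygen, a temporary ring that acidifies C6, blocks one face and masks the alcohol. Its carbonyl carbon leaves as CO2 when a palladium-catalysed decarboxylative allylation brings in the allyl group.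

Key step: step 6

Remark on the chemistry: the (R)-configured phosphoric acid of step 2 is assumed to steer the crotyl group to the Re face of aldehyde 3, as it does with benzaldehyde; if the sense were opposite, its enantiomer would be used.

Step 1
Reactants: 1 methoxyacetaldehyde
Product: 2 2-methoxyacrolein (2-methoxyprop-2-enal)
Conditions: aq. CH2O (37 %), pyrrolidine (10 mol %), EtCO2H (10 mol %), i-PrOH, 45 °C; distilled and used at once
Reagents that add atoms: formaldehyde, C=O
Why: Amine-catalysed Mannich-type α-methylenation, in which the enamine of 1 adds to the formaldehyde-derived iminium ion and β-elimination of pyrrolidine gives the 2-substituted acrolein, with no stereocentre formed.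

Step 2
Reactants: 3 3,4,5-trimethoxybenzaldehyde; 4 (Z)-crotylboronic acid pinacol ester
Product: 5 (1R,2S)-2-methyl-1-(3,4,5-trimethoxyphenyl)but-3-en-1-ol (syn)
Conditions: (R)-TRIP [(R)-3,3'-bis(2,4,6-triisopropylphenyl)-1,1'-binaphthyl-2,2'-diyl hydrogen phosphate] (5 mol %), toluene, 4 Å molecular sieves, −30 °C; aq. NaHCO3
Reagents that add atoms: none
Why: Brønsted-acid-catalysed crotylboration through a closed six-membered chair transition state, in which the Z-crotyl geometry becomes the syn methyl/hydroxyl relationship and the chiral acid, hydrogen-bonded to a boronate oxygen and the formyl hydrogen, should direct attack to the Re face (1R,2S).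

Step 3
Reactants: 5
Product: 6 (1R,2S)-2-methyl-1-(3,4,5-trimethoxyphenyl)butane-1,4-diol
Conditions: 9-borabicyclo[3.3.1]nonane (9-BBN, 2.2 equiv), THF, 0 °C to rt; then NaOH, H2O2, H2O, 0 °C
Reagents that add atoms: hydrogen peroxide, OO
Why: Anti-Markovnikov hydroboration–oxidation of the terminal alkene with a bulky dialkylborane places the hydroxyl on the terminal carbon and leaves both stereocentres untouched.

Step 4
Reactants: 6
Product: 7 (4S,5R)-4-methyl-5-(3,4,5-trimethoxyphenyl)oxolan-2-one (methyl and aryl cis)
Conditions: TEMPO (10 mol %), PhI(OAc)2 (2.5 equiv), CH2Cl2, rt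
Reagents that add atoms: none
Why: Oxoammonium oxidation is selective for the primary alcohol, the aldehyde is captured by the benzylic hydroxyl as the lactol and oxidised again (oxidative lactonisation of a 1,4-diol), which keeps both stereocentres and installs the temporary ring.

Step 5
Reactants: 7
Product: 8 (4S,5R)-3-acetyl-4-methyl-5-(3,4,5-trimethoxyphenyl)oxolan-2-one (C3 labile, partly enolised)
Conditions: LiN(i-Pr)2 (1.2 equiv), THF, −78 °C; N-methoxy-N-methylacetamide, −78 to 0 °C; aq. NH4Cl
Reagents that add atoms: N-methoxy-N-methylacetamide, CC(=O)N(C)OC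
Why: Claisen-type C-acylation of the lactone lithium enolate by an N-methoxy-N-methyl amide, whose chelated tetrahedral adduct collapses only on work-up so that no second addition occurs; the new C3 centre is configurationally labile and is erased in step 6.

Step 6
Reactants: 8; 2 (1.5 equiv)
Product: 11 (3R,4S,5S,9R)-9-methoxy-4-methyl-3-(3,4,5-trimethoxyphenyl)-2-oxaspiro[4.5]dec-7-ene-1,6-dione, via keto aldehyde 9 (not isolated), via ketol 10 (not isolated)
Conditions: Et3N (10 mol %), toluene, 0 °C to rt; then Bn2NH·CF3CO2H (20 mol %), 4 Å molecular sieves, 50 °C, same flask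
Reagents that add atoms: none
Why: Et3N-catalysed Michael addition of the enol of β-keto lactone 8 to the β-carbon of 2 gives keto aldehyde 9, and the ammonium salt then promotes intramolecular aldol addition of the acetyl methyl carbon to the aldehyde (ketol 10) and dehydration, so that the ring bond from the methylene to the quaternary carbon and the enone C=C bond are made in one flask. The closest known reaction type is the Robinson-type annulation of 2-substituted 1,3-dicarbonyl compounds with acroleins (Michael addition, then aldol condensation). The six-membered ring closes in a 6-(enolendo)-exo-trig mode. The spiro centre C5 is set by the lactone, since the cis methyl and aryl groups cover one face of the planar enol and the acceptor adds to the other. C9 is epimerisable in 9 (α to the aldehyde) and should be funnelled through the chair-like closure that keeps the methoxy group equatorial, the lactone carbonyl axial (dipole opposed to the ketone) and the branched lactone carbon equatorial, which places OMe anti to the lactone carbonyl (9R). The step needs C-alkylation at the methine and not at the methyl group (secured by the 1,3-dicarbonyl acidity) and a single aldol mode (secured because the quaternary carbon has no hydrogen and only the methyl ketone reaches the aldehyde through a six-membered ring).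

Step 7
Reactants: 11
Product: 14 prop-2-en-1-yl (1S,5R)-1-[(1R,2S)-1-(acetyloxy)-1-(3,4,5-trimethoxyphenyl)propan-2-yl]-5-methoxy-2-oxocyclohex-3-ene-1-carboxylate, via lithium carboxylate 12 (not isolated), via hydroxy ester 13 (not isolated)
Conditions: LiOH·H2O (1.1 equiv), THF/H2O, 0 °C; solvent exchange to DMF, allyl bromide, rt; then Ac2O, pyridine, DMAP (cat.), 0 °C to rt
Reagents that add atoms: lithium hydroxide, [Li+].[OH-]; allyl bromide, C=CCBr; acetic anhydride, CC(=O)OC(C)=O
Why: Saponification of the γ-lactone (the more electrophilic carbonyl, the hindered enone being left alone), SN2 O-alkylation of the carboxylate with allyl bromide and DMAP-catalysed acetylation of the freed benzylic alcohol, which also blocks relactonisation; no stereocentre is changed.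

Step 8
Reactants: 14
Product: 15 megaphone acetate, (1R,2S)-2-[(1R,5R)-5-methoxy-2-oxo-1-(prop-2-en-1-yl)cyclohex-3-en-1-yl]-1-(3,4,5-trimethoxyphenyl)propyl acetate
Conditions: Pd2(dba)3 (2.5 mol %), (S)-t-BuPHOX (6.25 mol %), toluene, 30 °C
Reagents that add atoms: none
Why: Tsuji decarboxylative allylation, in which zerovalent palladium ionises the allyl ester, the carboxylate loses CO2 and the cross-conjugated palladium enolate is allylated at the α'-carbon; the allyl group should enter anti to the pseudoaxial methoxy group (1,3-induction), the sense that the (S)-ligand also favours, giving the (1R) quaternary centre.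

Compound list
1 | methoxyacetaldehyde | COCC=O | starting material
2 | 2-methoxyacrolein (2-methoxyprop-2-enal) | C=C(OC)C=O | intermediate
3 | 3,4,5-trimethoxybenzaldehyde | COc1cc(C=O)cc(OC)c1OC | starting material
4 | (Z)-crotylboronic acid pinacol ester, 2-[(2Z)-but-2-en-1-yl]-4,4,5,5-tetramethyl-1,3,2-dioxaborolane | C/C=C\CB1OC(C)(C)C(C)(C)O1 | starting material
5 | (1R,2S)-2-methyl-1-(3,4,5-trimethoxyphenyl)but-3-en-1-ol | C=C[C@H](C)[C@@H](O)c1cc(OC)c(OC)c(OC)c1 | intermediate
6 | (1R,2S)-2-methyl-1-(3,4,5-trimethoxyphenyl)butane-1,4-diol | OCC[C@H](C)[C@@H](O)c1cc(OC)c(OC)c(OC)c1 | intermediate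
7 | (4S,5R)-4-methyl-5-(3,4,5-trimethoxyphenyl)oxolan-2-one | O=C1C[C@H](C)[C@@H](O1)c2cc(OC)c(OC)c(OC)c2 | intermediate
8 | (4S,5R)-3-acetyl-4-methyl-5-(3,4,5-trimethoxyphenyl)oxolan-2-one (C3 labile) | CC(=O)C1[C@H](C)[C@@H](OC1=O)c2cc(OC)c(OC)c(OC)c2 | intermediate
9 | (3S,4S,5R)-3-acetyl-3-(2-methoxy-3-oxopropyl)-4-methyl-5-(3,4,5-trimethoxyphenyl)oxolan-2-one (both epimers at the methoxy carbon) | CC(=O)[C@]1(CC(OC)C=O)[C@H](C)[C@@H](OC1=O)c2cc(OC)c(OC)c(OC)c2 | intermediate
10 | (3R,4S,5S)-8-hydroxy-9-methoxy-4-methyl-3-(3,4,5-trimethoxyphenyl)-2-oxaspiro[4.5]decane-1,6-dione (epimers at C8 and C9) | O=C1CC(O)C(OC)C[C@]12[C@H](C)[C@@H](OC2=O)c3cc(OC)c(OC)c(OC)c3 | intermediate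
11 | (3R,4S,5S,9R)-9-methoxy-4-methyl-3-(3,4,5-trimethoxyphenyl)-2-oxaspiro[4.5]dec-7-ene-1,6-dione | O=C1C=C[C@H](OC)C[C@]12[C@H](C)[C@@H](OC2=O)c3cc(OC)c(OC)c(OC)c3 | intermediate
12 | lithium (1S,5R)-1-[(1R,2S)-1-hydroxy-1-(3,4,5-trimethoxyphenyl)propan-2-yl]-5-methoxy-2-oxocyclohex-3-ene-1-carboxylate | [Li+].[O-]C(=O)[C@]1([C@H](C)[C@@H](O)c2cc(OC)c(OC)c(OC)c2)C[C@@H](OC)C=CC1=O | intermediate
13 | prop-2-en-1-yl (1S,5R)-1-[(1R,2S)-1-hydroxy-1-(3,4,5-trimethoxyphenyl)propan-2-yl]-5-methoxy-2-oxocyclohex-3-ene-1-carboxylate | C=CCOC(=O)[C@]1([C@H](C)[C@@H](O)c2cc(OC)c(OC)c(OC)c2)C[C@@H](OC)C=CC1=O | intermediate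
14 | prop-2-en-1-yl (1S,5R)-1-[(1R,2S)-1-(acetyloxy)-1-(3,4,5-trimethoxyphenyl)propan-2-yl]-5-methoxy-2-oxocyclohex-3-ene-1-carboxylate | C=CCOC(=O)[C@]1([C@H](C)[C@@H](OC(C)=O)c2cc(OC)c(OC)c(OC)c2)C[C@@H](OC)C=CC1=O | intermediate
15 | megaphone acetate, (1R,2S)-2-[(1R,5R)-5-methoxy-2-oxo-1-(prop-2-en-1-yl)cyclohex-3-en-1-yl]-1-(3,4,5-trimethoxyphenyl)propyl acetate | C=CC[C@]1([C@H](C)[C@@H](OC(C)=O)c2cc(OC)c(OC)c(OC)c2)C[C@@H](OC)C=CC1=O | target

Total step count: 8. Longest linear sequence: 7 steps (3 to 15, steps 2 to 8); step 1 is a one-step side branch.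

Steps most likely to fail

Step 6. The methoxy-bearing carbon equilibrates at the aldehyde stage and the bias of the closing chair may be too small to select one epimer. Polymerisation of 2 or retro-Claisen loss of the acetyl group may also erode the step. The fallback sets out from 7 and comes back at 11; it makes the two bonds one after the other, with the methoxy centre bought in. Butadiene monoxide and methanol give (2S)-2-methoxybut-3-en-1-ol F1 by palladium-catalysed dynamic kinetic asymmetric allylic etherification (Pd2(dba)3·CHCl3, N,N'-bis[2-(diphenylphosphino)benzoyl]-trans-cyclohexane-1,2-diamine of the appropriate hand, Et3B), and F1 is converted into its triflate F2 (Tf2O, 2,6-lutidine, −78 °C). Lactone 7 is C-acylated as in step 5, but with N-methoxy-N,3-dimethylbut-2-enamide, to the 3-(3-methylbut-2-enoyl) lactone F3. Its potassium enolate (KN(SiMe3)2, THF, −78 °C) is alkylated by F2 on the face opposite the lactone methyl group to diene F4. Ring-closing metathesis with the second-generation Grubbs catalyst (CH2Cl2, 40 °C) then closes the enone and gives 11 with the methoxy centre fixed.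

Step 8. The ester sits on a carbon flanked by a branched chain, so ionisation may be slow, the enolate may be protonated instead of allylated, and the facial bias may be insufficient. The fallback sets out from 11 and comes back at 15; it uses classical enolate alkylation on the free alcohol. Saponification of 11 (LiOH, THF/H2O), acidification and gentle warming decarboxylate the β-keto acid to hydroxy ketone F5. Its alkoxide–enolate dianion (LiN(i-Pr)2, 2.2 equiv, THF, −78 °C) is allylated with allyl bromide at the α'-carbon anti to the methoxy group to megaphone F6, and acetylation (Ac2O, pyridine, DMAP) gives 15.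

Step 7. The γ-hydroxy ester may close back to the lactone before it is capped, and hydroxide may cause decarboxylation on handling or retro-Claisen opening of the six-membered ring. The fallback sets out from 11 and comes back at 14; it replaces hydrolysis by alcoholysis with capping in the same flask. Lithium allyl oxide (allyl alcohol, LiN(SiMe3)2, THF, −40 °C) opens the lactone by transesterification, and acetic anhydride added to the cold mixture acetylates the liberated benzylic alkoxide before it can re-close. Unchanged 11 is recycled, and no new compound is made.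

Further compounds
F1 | step 6 | (2S)-2-methoxybut-3-en-1-ol | OC[C@@H](OC)C=C
F2 | step 6 | (2S)-2-methoxybut-3-en-1-yl trifluoromethanesulfonate | FC(F)(F)S(=O)(=O)OC[C@@H](OC)C=C
F3 | step 6 | (4S,5R)-4-methyl-3-(3-methylbut-2-enoyl)-5-(3,4,5-trimethoxyphenyl)oxolan-2-one | CC(C)=CC(=O)C1[C@H](C)[C@@H](OC1=O)c2cc(OC)c(OC)c(OC)c2
F4 | step 6 | (3S,4S,5R)-3-[(2R)-2-methoxybut-3-en-1-yl]-4-methyl-3-(3-methylbut-2-enoyl)-5-(3,4,5-trimethoxyphenyl)oxolan-2-one | CC(C)=CC(=O)[C@]1(C[C@@H](OC)C=C)[C@H](C)[C@@H](OC1=O)c2cc(OC)c(OC)c(OC)c2
F5 | step 8 | (4R)-6-[(1R,2S)-1-hydroxy-1-(3,4,5-trimethoxyphenyl)propan-2-yl]-4-methoxycyclohex-2-en-1-one (C6 epimers) | O=C1C=C[C@H](OC)CC1[C@H](C)[C@@H](O)c2cc(OC)c(OC)c(OC)c2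
F6 | step 8 | megaphone, (4R,6R)-6-[(1R,2S)-1-hydroxy-1-(3,4,5-trimethoxyphenyl)propan-2-yl]-4-methoxy-6-(prop-2-en-1-yl)cyclohex-2-en-1-one | C=CC[C@]1([C@H](C)[C@@H](O)c2cc(OC)c(OC)c(OC)c2)C[C@@H](OC)C=CC1=O
F0 | step 7 | none | none
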